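**Retrosynthetic overview**
- The enone is cut last by Claisen–Schmidt condensation into a ring-A methyl ketone and 4-hydroxybenzaldehyde, so ring B arrives in the final step.
- The tertiary alcohol comes from an isopropenyl group by Markovnikov hydration.
- Key disconnection: the C2–C3 bond (and O1–C2) of the dihydrofuran. C3 is an aldehyde carbon; C2, which ends up oxygen-bearing, is delivered as the carbanion of a chiral sulfonium ylide. The resulting epoxide is opened 5-endo by the ring-A phenoxide, and both stereocentres are set here.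
- The aldehyde comes from 2,4-dihydroxyacetophenone by Duff formylation; the sulfonium salt from isothiocineole and methallyl bromide.
- Ring order: ring A is bought, the dihydrofuran ring is formed in the key step, ring B is attached last.

Assumption: (1S,4S,5S)-isothiocineole is bought (it is otherwise one step from (S)-limonene, sulfur and γ-terpinene).
Assumption: the ylide of (1R,4R,5R)-isothiocineole gives trans-epoxides of the (R,R)-stilbene-oxide sense (my recollection, supported by a steric model of the ylide, not checked against data), so its (1S,4S,5S) enantiomer is used; if the sense proves opposite, the mirror-image sulfide is used with nothing else changed.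

**Step 1**
Reactants: 1 2,4-dihydroxyacetophenone
Product: 3 3-acetyl-2,6-dihydroxybenzaldehyde, via N-methyl aldimine 2 (not isolated)
Conditions: hexamethylenetetramine (2 equiv), CF3CO2H, 90 °C; then 3 M aq. HCl, 60 °C
Reagents that add atoms: hexamethylenetetramine C1N2CN3CN1CN(C2)C3; water O
Why: Duff formylation: the iminium ion from hexamethylenetetramine attacks the most nucleophilic ring position, the one between the two hydroxyls; an internal hydride shift gives aldimine 2, which the aqueous acid hydrolyses to the aldehyde (the minor 5-formyl isomer is removed by chromatography; no stereocentre is formed).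

**Step 2**
Reactants: 4 (1S,4S,5S)-isothiocineole; 5 3-bromo-2-methylprop-1-ene
Product: 6 (1S,4S,5S,6S)-4,7,7-trimethyl-6-(2-methylprop-2-en-1-yl)-6-thiabicyclo[3.2.1]octan-6-ium trifluoromethanesulfonate
Conditions: LiOSO2CF3, CH2Cl2/H2O, rt, 24 h
Reagents that add atoms: lithium trifluoromethanesulfonate [Li+].[O-]S(=O)(=O)C(F)(F)F
Why: SN2 S-alkylation of the thioether by the allylic bromide with triflate metathesis; only the exo lone pair of sulfur (the one facing the one-carbon bridge) is accessible, so a single sulfonium diastereomer (6S) forms.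

**Step 3**
Reactants: 3 3-acetyl-2,6-dihydroxybenzaldehyde; 6 (1S,4S,5S,6S)-4,7,7-trimethyl-6-(2-methylprop-2-en-1-yl)-6-thiabicyclo[3.2.1]octan-6-ium trifluoromethanesulfonate
Product: 9 1-[(2R,3S)-3,4-dihydroxy-2-(prop-1-en-2-yl)-2,3-dihydro-1-benzofuran-5-yl]ethan-1-one, via sulfonium ylide 7 (not isolated), via trans-vinyl epoxide 8 (not isolated)
Conditions: 6, KN(SiMe3)2 (1.15 equiv), THF, −78 °C; add dipotassium salt of 3 [3, KN(SiMe3)2 (2.05 equiv), THF/DMPU 4:1], −78 → 0 °C; then AcOH (1.1 equiv), 40 °C; AcOH work-up (4 recovered)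
Reagents that add atoms: none
Why: Proposed new method: the ylide carbon of 7 is a carbanion at what becomes the oxygen-bearing C2, a reversed-polarity partner for the aldehyde carbon, so the C2–C3 bond of the 1,2-dioxygenated unit is made directly; with both phenols deprotonated nothing in the flask can protonate the ylide, and the alkoxide of the anti-betaine closes to the trans-epoxide 8 as in asymmetric sulfonium-ylide (Corey–Chaykovsky-type) epoxidation, the ylide reacting on its face remote from the CMe2 group so that both epoxide carbons are S; after AcOH protonates the acetyl-chelated phenoxide, the phenoxide para to the acetyl group opens the allylic epoxide carbon 5-endo with inversion, which gives the 2,3-trans ring (2R,3S) with C3 untouched; the closest known reactions are the asymmetric sulfonium-ylide epoxidation of aryl aldehydes and the sulfur-ylide annulation of salicylaldehyde salts to 2,3-dihydrobenzofuran-3-ols.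

**Step 4**
Reactants: 9 1-[(2R,3S)-3,4-dihydroxy-2-(prop-1-en-2-yl)-2,3-dihydro-1-benzofuran-5-yl]ethan-1-one
Product: 10 1-[(2S,3S)-3,4-dihydroxy-2-(2-hydroxypropan-2-yl)-2,3-dihydro-1-benzofuran-5-yl]ethan-1-one
Conditions: Co(acac)2 (20 mol%), PhSiH3 (2.5 equiv), O2 (1 atm), THF, rt
Reagents that add atoms: dioxygen O=O
Why: Mukaiyama hydration: hydrogen-atom transfer from the cobalt hydride to the 1,1-disubstituted alkene gives the tertiary radical, which is trapped by O2 and reduced to the tertiary alcohol; no stereocentre is touched, and the C2 descriptor changes from R to S only because the new CMe2OH group outranks C3.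

**Step 5**
Reactants: 10 1-[(2S,3S)-3,4-dihydroxy-2-(2-hydroxypropan-2-yl)-2,3-dihydro-1-benzofuran-5-yl]ethan-1-one; 11 4-hydroxybenzaldehyde
Product: 13 brosimacutin G, via aldol adduct 12 (not isolated)
Conditions: KOH (50% aq., 15 equiv), EtOH, rt, 48 h, Ar; then cold aq. AcOH to pH 6
Reagents that add atoms: none
Why: Claisen–Schmidt condensation: the methyl ketone enolate adds to the aldehyde and E1cB loss of water from aldol 12 gives the more stable (E)-enone; the two ring stereocentres carry no acidic hydrogen and are kept, and the acid-sensitive benzylic alcohol sees only mild acid on neutralisation.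

**Compound list**
1 | 1-(2,4-dihydroxyphenyl)ethan-1-one (2,4-dihydroxyacetophenone) | CC(=O)c1ccc(O)cc1O | starting material
2 | 1-{2,4-dihydroxy-3-[(E)-(methylimino)methyl]phenyl}ethan-1-one (Duff aldimine, not isolated) | CC(=O)c1ccc(O)c(/C=N/C)c1O | intermediate
3 | 3-acetyl-2,6-dihydroxybenzaldehyde | CC(=O)c1ccc(O)c(C=O)c1O | intermediate
4 | (1S,4S,5S)-4,7,7-trimethyl-6-thiabicyclo[3.2.1]octane (isothiocineole, enantiomer derived from (S)-limonene) | C[C@H]1CC[C@H]2C[C@@H]1SC2(C)C | starting material
5 | 3-bromo-2-methylprop-1-ene (methallyl bromide) | CC(=C)CBr | starting material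
6 | (1S,4S,5S,6S)-4,7,7-trimethyl-6-(2-methylprop-2-en-1-yl)-6-thiabicyclo[3.2.1]octan-6-ium trifluoromethanesulfonate | C[C@H]1CC[C@H]2C[C@@H]1[S@+](CC(C)=C)C2(C)C.[O-]S(=O)(=O)C(F)(F)F | intermediate
7 | sulfonium 2-methylallylide derived from 6 (not isolated) | C[C@H]1CC[C@H]2C[C@@H]1[S@+]([CH-]C(C)=C)C2(C)C | intermediate
8 | 1-{2,4-dihydroxy-3-[(2S,3S)-3-(prop-1-en-2-yl)oxiran-2-yl]phenyl}ethan-1-one (trans; present as its potassium phenoxide, not isolated) | CC(=O)c1ccc(O)c([C@@H]2O[C@H]2C(C)=C)c1O | intermediate
9 | 1-[(2R,3S)-3,4-dihydroxy-2-(prop-1-en-2-yl)-2,3-dihydro-1-benzofuran-5-yl]ethan-1-one (2,3-trans) | C=C(C)[C@H]1Oc2ccc(C(C)=O)c(O)c2[C@@H]1O | intermediate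
10 | 1-[(2S,3S)-3,4-dihydroxy-2-(2-hydroxypropan-2-yl)-2,3-dihydro-1-benzofuran-5-yl]ethan-1-one (2,3-trans) | CC(C)(O)[C@H]1Oc2ccc(C(C)=O)c(O)c2[C@@H]1O | intermediate
11 | 4-hydroxybenzaldehyde | O=Cc1ccc(O)cc1 | starting material
12 | 1-[(2S,3S)-3,4-dihydroxy-2-(2-hydroxypropan-2-yl)-2,3-dihydro-1-benzofuran-5-yl]-3-hydroxy-3-(4-hydroxyphenyl)propan-1-one (aldol adduct, both carbinol epimers, not isolated) | CC(C)(O)[C@H]1Oc2ccc(C(=O)CC(O)c3ccc(O)cc3)c(O)c2[C@@H]1O | intermediate
13 | brosimacutin G, (E)-1-[(2S,3S)-3,4-dihydroxy-2-(2-hydroxypropan-2-yl)-2,3-dihydro-1-benzofuran-5-yl]-3-(4-hydroxyphenyl)prop-2-en-1-one | CC(C)(O)[C@H]1Oc2ccc(C(=O)/C=C/c3ccc(O)cc3)c(O)c2[C@@H]1O | target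

**Step count and risks**
Total steps: 5. Longest linear sequence: 4 steps (1 → 3 → 9 → 10 → 13 through steps 1, 3, 4 and 5); step 2 is a one-step side branch.

Step 3 is the most likely to fail. The aldehyde of the dianion is a weak electrophile. A phenoxide could also displace the sulfonium group in the betaine directly, which would give the 2,3-cis ring. The chelated phenoxide could close the ring instead and give the 7-acetyl regioisomer. The fallback sets out from 3. Both phenols are silylated (t-BuMe2SiCl, imidazole, DMF, 40 °C) to give 3-acetyl-2,6-bis[(tert-butyldimethylsilyl)oxy]benzaldehyde F1, a neutral aryl aldehyde of the kind for which the ylide epoxidation is established. F1 is treated with 6 and Cs2CO3 in MeCN at 0 °C to give the isolable 1-{2,4-bis[(tert-butyldimethylsilyl)oxy]-3-[(2S,3S)-3-(prop-1-en-2-yl)oxiran-2-yl]phenyl}ethan-1-one F2. Bu4NF (2.2 equiv) buffered with AcOH (1.1 equiv) in THF then frees the phenols, and the phenoxide para to the acetyl group opens the epoxide with inversion; the fallback comes back to the route at 9.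

Step 5 is the second risk. The phenoxide of 4-hydroxybenzaldehyde is a sluggish electrophile, the 2'-hydroxychalcone can close to the flavanone, and the triol has to survive strong base. The fallback sets out from 10, which is condensed with commercial 4-(prop-2-en-1-yloxy)benzaldehyde (KOH, EtOH, rt) to give (E)-1-[(2S,3S)-3,4-dihydroxy-2-(2-hydroxypropan-2-yl)-2,3-dihydro-1-benzofuran-5-yl]-3-[4-(prop-2-en-1-yloxy)phenyl]prop-2-en-1-one F3. The allyl ether is then removed under neutral conditions with Pd(PPh3)4 (5 mol%) and morpholine in THF at rt; the fallback comes back at 13.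

Step 1 is the third risk. Duff formylations are low-yielding, and the 5-formyl isomer and diformylation compete. The fallback sets out from 1, which is iodinated between the two hydroxyls (I2, HIO3, EtOH/H2O, rt) to give 1-(2,4-dihydroxy-3-iodophenyl)ethan-1-one F4. A palladium-catalysed reductive carbonylation (Pd(OAc)2, 1,3-bis(diphenylphosphino)propane, CO 1 atm, HCO2Na, DMF, 90 °C) then installs the aldehyde; the fallback comes back at 3.

**Further compounds**
F1 | step 3 | 3-acetyl-2,6-bis[(tert-butyldimethylsilyl)oxy]benzaldehyde | CC(=O)c1ccc(O[Si](C)(C)C(C)(C)C)c(C=O)c1O[Si](C)(C)C(C)(C)C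
F2 | step 3 | 1-{2,4-bis[(tert-butyldimethylsilyl)oxy]-3-[(2S,3S)-3-(prop-1-en-2-yl)oxiran-2-yl]phenyl}ethan-1-one | CC(=O)c1ccc(O[Si](C)(C)C(C)(C)C)c([C@@H]2O[C@H]2C(C)=C)c1O[Si](C)(C)C(C)(C)C
F3 | step 5 | (E)-1-[(2S,3S)-3,4-dihydroxy-2-(2-hydroxypropan-2-yl)-2,3-dihydro-1-benzofuran-5-yl]-3-[4-(prop-2-en-1-yloxy)phenyl]prop-2-en-1-one | CC(C)(O)[C@H]1Oc2ccc(C(=O)/C=C/c3ccc(OCC=C)cc3)c(O)c2[C@@H]1O
F4 | step 1 | 1-(2,4-dihydroxy-3-iodophenyl)ethan-1-one | CC(=O)c1ccc(O)c(I)c1O
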